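**Plan**

1. Retrosynthesis: the aryl acetate C–O bond is cut first. Then, in each resorcinol ring, the bond between the tether-bearing ring carbon and its ring neighbour is cut; that neighbour carried a carboxyl group, later lost as CO2. Last come the two bonds joining the diacid carbonyl carbons to the terminal carbon of a keto-dioxinone, which itself divides into 2,2,6-trimethyl-1,3-dioxin-4-one and an acetyl unit.
2. Enabling feature: each ring is a 5-alkylbenzene-1,3-diol, the fold of a 3,5,7-triketo acid in which ring C5 is the old acyl carbon and C1/C3 are old ketone carbons. The 16-carbon tether plus the two ring carbons carrying it are the C18 chain and C9 Z-olefin of (Z)-octadec-9-enedioic acid.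
3. Forward: dioxinone 1 and acetyl chloride 2 give keto-dioxinone 4, and diacid 5 gives bis(N-methoxy-N-methylamide) 7. The dianion of 4 is joined to both ends of 7 to give bis(diketo-dioxinone) 9.
4. Both benzene rings then arise together in one flask by amine-triggered aldol aromatisation (9 to 10). Saponification with decarboxylation gives tetraol 12, and a single acetylation gives target 13.
5. Stereochemistry: there is no stereocentre. The only stereo-element, the Z-olefin, is bought with the diacid and meets no metal, radical, oxidant or strong acid that could isomerise it.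

Key step: step 4

Remark: the four phenolic hydroxyls of tetraol 12 are equivalent (two per ring, the rings related by the molecular symmetry), so only one monoacetate exists and it is the target; 9 is drawn as its all-keto tautomer, and diacid 5 is taken as the commercial, geometrically pure Z isomer.

**Step 1**
Reactants: 1 2,2,6-trimethyl-4H-1,3-dioxin-4-one; 2 acetyl chloride
Product: 4 2,2-dimethyl-6-(2-oxopropyl)-4H-1,3-dioxin-4-one, via lithium dienolate 3 (not isolated)
Conditions: LiN(SiMe3)2 (1.0 equiv per 1), THF, −78 °C; AcCl (0.5 equiv per 1), −78 to −20 °C; 1 M HCl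
Reagents that add atoms: lithium bis(trimethylsilyl)amide, [Li+].C[Si](C)(C)[N-][Si](C)(C)C (supplies only the lithium of 3; nothing of it remains in 4)
Why: Kinetic deprotonation of the 6-methyl group gives the lithium dienolate, which undergoes a vinylogous Claisen-type C-acylation at its exocyclic γ-carbon with the acid chloride, the second equivalent of dienolate taking up the acidic proton of 4 so that over-acylation is held back.

**Step 2**
Reactants: 5 (Z)-octadec-9-enedioic acid
Product: 7 (Z)-N1,N18-dimethoxy-N1,N18-dimethyloctadec-9-enediamide, via bis(imidazolide) 6 (not isolated)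
Conditions: CDI (2.2 equiv), CH2Cl2, rt; MeNH(OMe)·HCl (2.6 equiv), rt
Reagents that add atoms: 1,1'-carbonyldiimidazole, O=C(n1ccnc1)n1ccnc1 (its imidazolyl groups stand in 6 only); N,O-dimethylhydroxylamine hydrochloride, CNOC.Cl
Why: Acyl-imidazolide activation followed by aminolysis (amide formation under near-neutral conditions) should convert both carboxyls into N-methoxy-N-methylamides without touching the isolated Z-olefin.

**Step 3**
Reactants: 4 2,2-dimethyl-6-(2-oxopropyl)-4H-1,3-dioxin-4-one (2.6 equiv); 7 (Z)-N1,N18-dimethoxy-N1,N18-dimethyloctadec-9-enediamide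
Product: 9 (Z)-1,24-bis(2,2-dimethyl-4-oxo-4H-1,3-dioxin-6-yl)tetracos-12-ene-2,4,21,23-tetraone, via dilithium dianion 8 (not isolated)
Conditions: 4, LiN(iPr)2 (2.05 equiv per 4), THF, −78 to −40 °C; 7 (1.0 equiv), −78 to 0 °C; 1 M HCl to pH 3; short silica plug, used at once
Reagents that add atoms: lithium diisopropylamide, [Li+].CC(C)[N-]C(C)C (supplies only the lithium of 8)
Why: This is a two-fold crossed Claisen condensation of a 1,3-dicarbonyl dianion, which reacts at its terminal, last-formed carbanion carbon, while the chelated tetrahedral adduct of each N-methoxy-N-methylamide should survive until the acidic quench, so that neither double addition nor proton transfer from product to unreacted dianion interferes.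

**Step 4**
Reactants: 9 (Z)-1,24-bis(2,2-dimethyl-4-oxo-4H-1,3-dioxin-6-yl)tetracos-12-ene-2,4,21,23-tetraone
Product: 10 (Z)-1,16-bis(7-hydroxy-2,2-dimethyl-4-oxo-4H-benzo[d][1,3]dioxin-5-yl)hexadec-8-ene
Conditions: Et3N (10 equiv), CH2Cl2 (0.02 M), rt; wash with 1 M HCl
Reagents that add atoms: none
Why: Et3N removes a proton from the methylene flanked by the dioxinone ring and the first ketone at each terminus, and the resulting vinylogous enolate adds through its α-carbon (dioxinone C5) to the chain-terminal ketone, the former diacid carbonyl, after which E1cB loss of water and enolisation of the remaining ring ketone give the phenol. The closest known reaction is the amine- or carbonate-mediated aromatisation of 6-(2,4-dioxoalkyl)-1,3-dioxin-4-ones to isopropylidene-protected β-resorcylates, the laboratory form of the orsellinate-type polyketide aldol condensation, here run at two identical and independent termini of one chain. Each benzene ring closes by a 6-(enolexo)-exo-trig aldol addition that forms the C–C bond between dioxinone C5 and the ketone carbon carrying the tether. No stereocentre is formed, and the Z-olefin, seven methylenes from either reacting site, meets only a tertiary amine at room temperature. The selectivity needed is aldol closure over Claisen closure to an acylphloroglucinol and over O-cyclisation to a pyranone: the dioxinone holds its carbonyl carbon trans to the side chain across the C5=C6 double bond, out of reach of any chain nucleophile in a six-membered transition state, and it keeps the C6 oxygen locked in the acetal so that no free 1,3,5-tricarbonyl unit is available. Intermolecular aldol reaction between termini should be suppressed by the dilution, the six-membered intramolecular closure being much faster.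

**Step 5**
Reactants: 10 (Z)-1,16-bis(7-hydroxy-2,2-dimethyl-4-oxo-4H-benzo[d][1,3]dioxin-5-yl)hexadec-8-ene
Product: 12 5,5'-[(Z)-hexadec-8-ene-1,16-diyl]bis(benzene-1,3-diol), via bis(resorcylic acid) 11 (not isolated)
Conditions: 6 M aq. KOH, MeOH, argon (degassed), sealed tube, 120 °C; then 2 M HCl to pH 2, 0 °C to rt
Reagents that add atoms: potassium hydroxide, [K+].[OH-] (its oxygen stands only in the carboxyl groups of 11 and leaves again as carbon dioxide)
Why: Hydroxide opens each aryl-fused dioxinone (ester saponification with loss of acetone) and the resulting 2,4-dihydroxybenzoates, having an electron-rich ipso carbon, should undergo protodecarboxylation on heating, as in the classical one-pot saponification–decarboxylation route to 5-alkylresorcinols such as olivetol, while the isolated Z-olefin is inert to hot alkali and exclusion of air protects the resorcinols.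

**Step 6**
Reactants: 12 5,5'-[(Z)-hexadec-8-ene-1,16-diyl]bis(benzene-1,3-diol)
Product: 13 Oncostemonol B, 3-[(Z)-16-(3,5-dihydroxyphenyl)hexadec-8-en-1-yl]-5-hydroxyphenyl acetate
Conditions: Ac2O (0.6 equiv, slow addition), pyridine (2 equiv), THF (dilute), −20 to 0 °C; chromatography, recovered 12 resubmitted
Reagents that add atoms: acetic anhydride, CC(=O)OC(C)=O
Why: This is a pyridine-mediated O-acylation of a phenol by an anhydride in which, the four hydroxyls of 12 being symmetry-equivalent, every first acetylation gives 13, and substoichiometric, slowly added anhydride should keep the acetylated fraction mainly at the monoacetate, with unreacted 12 recovered and over-acetylated material returned to 12 by K2CO3/MeOH.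

**Compound list**

1 | 2,2,6-trimethyl-4H-1,3-dioxin-4-one | CC1=CC(=O)OC(C)(C)O1 | starting material
2 | acetyl chloride | CC(=O)Cl | starting material
3 | lithium dienolate of 1 (lithium 2,2-dimethyl-6-methylidene-1,3-dioxin-4-olate) | [Li+].C=C1C=C([O-])OC(C)(C)O1 | intermediate (not isolated)
4 | 2,2-dimethyl-6-(2-oxopropyl)-4H-1,3-dioxin-4-one | CC(=O)CC1=CC(=O)OC(C)(C)O1 | intermediate
5 | (Z)-octadec-9-enedioic acid | OC(=O)CCCCCCC/C=C\CCCCCCCC(=O)O | starting material
6 | (Z)-1,18-di(1H-imidazol-1-yl)octadec-9-ene-1,18-dione (bis(imidazolide)) | O=C(CCCCCCC/C=C\CCCCCCCC(=O)n1ccnc1)n1ccnc1 | intermediate (not isolated)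
7 | (Z)-N1,N18-dimethoxy-N1,N18-dimethyloctadec-9-enediamide | CON(C)C(=O)CCCCCCC/C=C\CCCCCCCC(=O)N(C)OC | intermediate
8 | dilithium dianion of 4 (bis-enolate form) | [Li+].[Li+].C=C([O-])C=C1C=C([O-])OC(C)(C)O1 | intermediate (not isolated)
9 | (Z)-1,24-bis(2,2-dimethyl-4-oxo-4H-1,3-dioxin-6-yl)tetracos-12-ene-2,4,21,23-tetraone | CC1(C)OC(CC(=O)CC(=O)CCCCCCC/C=C\CCCCCCCC(=O)CC(=O)CC2=CC(=O)OC(C)(C)O2)=CC(=O)O1 | intermediate
10 | (Z)-1,16-bis(7-hydroxy-2,2-dimethyl-4-oxo-4H-benzo[d][1,3]dioxin-5-yl)hexadec-8-ene | CC1(C)Oc2cc(O)cc(CCCCCCC/C=C\CCCCCCCc3cc(O)cc4OC(C)(C)OC(=O)c34)c2C(=O)O1 | intermediate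
11 | 6,6'-[(Z)-hexadec-8-ene-1,16-diyl]bis(2,4-dihydroxybenzoic acid) | OC(=O)c1c(O)cc(O)cc1CCCCCCC/C=C\CCCCCCCc1cc(O)cc(O)c1C(O)=O | intermediate (not isolated)
12 | 5,5'-[(Z)-hexadec-8-ene-1,16-diyl]bis(benzene-1,3-diol) | Oc1cc(O)cc(CCCCCCC/C=C\CCCCCCCc2cc(O)cc(O)c2)c1 | intermediate
13 | Oncostemonol B, 3-[(Z)-16-(3,5-dihydroxyphenyl)hexadec-8-en-1-yl]-5-hydroxyphenyl acetate | CC(=O)Oc1cc(O)cc(CCCCCCC/C=C\CCCCCCCc2cc(O)cc(O)c2)c1 | target

**Step count and risks**

Total step count: 6. Longest linear sequence: 5 steps (1 to 13 through steps 1, 3, 4, 5, 6; equally 5 to 13 through steps 2, 3, 4, 5, 6).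

Steps most likely to fail:

Step 3. The two-fold acylation may stall after the first amide has reacted, or the dianion may be consumed by proton transfer, so that chain joining stays incomplete at one end. The fallback replaces the dianion by a soft magnesium enolate whose regiochemistry is fixed by an ester; it sets out from 5 (and from 1 by way of 3) and returns at 9. Diacid 5 is treated with oxalyl chloride and catalytic DMF in CH2Cl2 to give (Z)-octadec-9-enedioyl dichloride F1. In parallel, lithium dienolate 3, made from 1 as in step 1, is C-acylated with allyl malonyl chloride (allyl 3-chloro-3-oxopropanoate) to give allyl 4-(2,2-dimethyl-4-oxo-4H-1,3-dioxin-6-yl)-3-oxobutanoate F2. Soft enolisation of F2 (2.2 equiv) with MgCl2 and pyridine in CH2Cl2 at 0 °C and C-acylation at its β-keto ester methylene by F1 should give diallyl (Z)-2,21-bis[(2,2-dimethyl-4-oxo-4H-1,3-dioxin-6-yl)acetyl]-3,20-dioxodocos-11-enedioate F3. Deallylation with catalytic Pd(PPh3)4 (zerovalent palladium) and morpholine in THF at 0 °C, with spontaneous decarboxylation of the β-keto acids, then delivers 9.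

Step 4. One terminus may aromatise while the other stalls at the aldol (β-hydroxy ketone) stage, or termini may condense intermolecularly. The fallback changes the cyclising substrate from the dioxinone to an open triketo ester while forming the same two ring bonds; it sets out from 9 and returns at 11, which the conditions of step 5 carry on to 12. Heating 9 with methanol in toluene at 110 °C (sealed tube) should expel acetone by retro-[4+2] fragmentation and trap both acylketenes as dimethyl (Z)-3,5,7,24,26,28-hexaoxotriacont-15-enedioate F4. Cs2CO3 in MeOH at rt (aldol closure) followed by methanolic HCl (dehydration) should give dimethyl 6,6'-[(Z)-hexadec-8-ene-1,16-diyl]bis(2,4-dihydroxybenzoate) F5. Aqueous KOH/MeOH at 120 °C saponifies F5 to 11.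

Step 6. The first acetyl group does not slow the second, and local excess of anhydride during mixing can push the product distribution beyond the monoacetate. The fallback replaces kinetically controlled acylation by an equilibrium redistribution of acetyl groups; it sets out from 12 and returns at 13. Part of 12 is peracetylated (excess Ac2O, pyridine, catalytic DMAP, CH2Cl2) to the easily purified (Z)-1,16-bis(3,5-diacetoxyphenyl)hexadec-8-ene F6. One part of F6 and three parts of 12 are stirred with catalytic K2CO3 in dry DMF at rt, where phenoxide-to-aryl-acetate acyl transfer should spread the acetyl groups to the equilibrium mixture averaging one acetate per molecule. Target 13 is separated and all other fractions are pooled and re-equilibrated.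

**Further compounds**

F1 | step 3 | (Z)-octadec-9-enedioyl dichloride | ClC(=O)CCCCCCC/C=C\CCCCCCCC(=O)Cl
F2 | step 3 | allyl 4-(2,2-dimethyl-4-oxo-4H-1,3-dioxin-6-yl)-3-oxobutanoate | C=CCOC(=O)CC(=O)CC1=CC(=O)OC(C)(C)O1
F3 | step 3 | diallyl (Z)-2,21-bis[(2,2-dimethyl-4-oxo-4H-1,3-dioxin-6-yl)acetyl]-3,20-dioxodocos-11-enedioate | C=CCOC(=O)C(C(=O)CC1=CC(=O)OC(C)(C)O1)C(=O)CCCCCCC/C=C\CCCCCCCC(=O)C(C(=O)OCC=C)C(=O)CC1=CC(=O)OC(C)(C)O1
F4 | step 4 | dimethyl (Z)-3,5,7,24,26,28-hexaoxotriacont-15-enedioate | COC(=O)CC(=O)CC(=O)CC(=O)CCCCCCC/C=C\CCCCCCCC(=O)CC(=O)CC(=O)CC(=O)OC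
F5 | step 4 | dimethyl 6,6'-[(Z)-hexadec-8-ene-1,16-diyl]bis(2,4-dihydroxybenzoate) | COC(=O)c1c(O)cc(O)cc1CCCCCCC/C=C\CCCCCCCc1cc(O)cc(O)c1C(=O)OC
F6 | step 6 | (Z)-1,16-bis(3,5-diacetoxyphenyl)hexadec-8-ene | CC(=O)Oc1cc(OC(C)=O)cc(CCCCCCC/C=C\CCCCCCCc2cc(OC(C)=O)cc(OC(C)=O)c2)c1
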